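**Plan**
1. Retrosynthesis removes the C4–C5 epoxide (back to the E alkene), the O8 ester (alcohol plus Sharpless-derived (2S,3R)-epoxy acid), the lactone C12–O6 bond (2-methylene-1,4-diol) and the C10–C14 bond (enol triflate plus CO/MeOH).
2. What remains is a ten-membered ring holding the 1,5-diene C10=C1–C2–C3–C4=C5 with oxygen on C10: a retro-[3,3] shift cuts C2–C3 and restores C5–C10, giving a cis-1-vinyl-2-isopropenylcyclohexan-1-olate. The cyclohexane C5–C10 is a temporary ring and the C10 oxyanion the activating group, later exchanged for C14.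
3. Forward, the six-membered ring is bought as (1S,2S)-3-bromocyclohexa-3,5-diene-1,2-diol (O8, O9). C6–O and C7–C11 come from an O8-tethered phosphonoacetate opening a C6–C7 epoxide. C5 and C10 come from an O9-directed epoxide, isopropenyl opening, oxidation and vinyl addition.
4. Then follow ring expansion (ten-membered ring), carbonylation (C14), oxidative lactonization (lactone ring), acylation of O8, release of O9–H and epoxidation of C4=C5 last.
5. Stereochemistry: C8/C9 from the enzymatically derived diol; C6/C7 by anti epoxidation and intramolecular SN2; C5 by trans-diaxial epoxide opening; C10 by chelation-controlled addition; both ring-alkene geometries from the chair transition state; C4/C5 by peripheral epoxidation; the acyl epoxide by Sharpless epoxidation.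

Key step: step 17

Remark: atoms carry the numbers of the target throughout (ring C1–C10; lactone carbons C11, C12 (C=O), C13 (=CH2); ester carbon C14; methyl C15; O6, O8, O9 on C6, C8, C9). "The O8/O9 face" is the face of the six-membered ring that carries O8 and O9.
Remark: acetal 2 should form as both epimers at the acetal carbon, a centre that is lost in step 2; its SMILES leaves that centre open.

Step 1
Reactants: 1 (1S,2S)-3-bromocyclohexa-3,5-diene-1,2-diol
Product: 2 3,4-dimethoxybenzylidene acetal of 1 (cis-fused 2-aryl-1,3-dioxolane on O8/O9)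
Conditions: ArCH(OMe)2 (Ar = 3,4-dimethoxyphenyl), camphorsulfonic acid (cat.), CH2Cl2, rt
Reagents that add atoms: 3,4-dimethoxybenzaldehyde dimethyl acetal, COC(OC)c1ccc(OC)c(OC)c1
Why: Acid-catalysed transacetalization ties the cis-diol into a cyclic arylidene acetal under conditions mild enough to avoid dehydration of the diene diol to a phenol.

Step 2
Reactants: 2 3,4-dimethoxybenzylidene acetal of 1
Product: 3 bromodiene mono-ether (O9, next to C–Br, as 3,4-dimethoxybenzyl (DMPM) ether; O8–H free)
Conditions: i-Bu2AlH, CH2Cl2, −78 to 0 °C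
Reagents that add atoms: none
Why: Regioselective reductive acetal opening: i-Bu2AlH should bind the less hindered, more basic O8 (remote from bromine), so hydride delivery leaves the benzyl-type group on O9 and frees O8–H.

Step 3
Reactants: 3 bromodiene mono-ether
Product: 4 O8-(diethoxyphosphoryl)acetate of 3
Conditions: (EtO)2P(O)CH2CO2H, dicyclohexylcarbodiimide, DMAP (cat.), CH2Cl2, 0 °C to rt
Reagents that add atoms: diethylphosphonoacetic acid, OC(=O)CP(=O)(OCC)OCC
Why: Steglich esterification attaches the future C11–C12 unit to O8 as a tether without touching a stereocentre.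

Step 4
Reactants: 4 O8-(diethoxyphosphoryl)acetate
Product: 5 6,7-epoxide of 4 (epoxide oxygen on the face opposite O8/O9)
Conditions: mCPBA, NaHCO3, CH2Cl2, 0 °C to rt
Reagents that add atoms: 3-chloroperoxybenzoic acid, OOC(=O)c1cccc(Cl)c1
Why: Prilezhaev epoxidation should occur only at the bromine-free C6=C7 alkene and anti to the O8 and O9 substituents, which sets C6–O and C7–O on the face opposite O8.

Step 5
Reactants: 5 bromo vinyl epoxide
Product: 6 debrominated vinyl epoxide (C5=C10 cis-alkene)
Conditions: Bu3SnH, AIBN (cat.), benzene, 80 °C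
Reagents that add atoms: none
Why: Radical hydrodebromination (tin hydride chain reduction of the vinyl bromide) removes the regiocontrol element once the epoxide is in place.

Step 6
Reactants: 6 debrominated vinyl epoxide
Product: 8 cis-fused α-methylene γ-lactone (O8–C12(=O)–C11(=C13H2)–C7; C6–OH trans to C7–C11; C5=C10; O9-DMPM), via sodium phosphonate carbanion 7 (not isolated)
Conditions: NaH, THF, 0 to 40 °C; then (CH2O)n, rt
Reagents that add atoms: formaldehyde (as paraformaldehyde), C=O
Why: Intramolecular SN2 epoxide opening by the phosphonate-stabilized carbanion (exo mode, five-membered ring, attack at C7 anti to the epoxide oxygen) should give the cis-fused lactone with C7–C11 cis to O8 and C6–OH trans to it, after which Horner–Wadsworth–Emmons methylenation of carbanion 7 with formaldehyde installs C13.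

Step 7
Reactants: 8 cis-fused α-methylene γ-lactone
Product: 9 C6-O-tert-butyldimethylsilyl ether of 8
Conditions: t-BuMe2SiOTf, 2,6-lutidine, CH2Cl2, −78 °C
Reagents that add atoms: tert-butyldimethylsilyl trifluoromethanesulfonate, CC(C)(C)[Si](C)(C)OS(=O)(=O)C(F)(F)F
Why: Silylation blocks the C6 hydroxyl so that it cannot direct the later epoxidation to its own face.

Step 8
Reactants: 9 C6-O-silyl lactone
Product: 10 diol (C7 bears 3-hydroxyprop-1-en-2-yl; C8–OH free)
Conditions: i-Bu2AlH (excess), CH2Cl2, −78 to 0 °C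
Reagents that add atoms: none
Why: Hydride 1,2-reduction of the α-methylene lactone to the 2-methylene-1,4-diol releases O8 and turns C12 into the allylic alcohol from which the C6 lactone is made later.

Step 9
Reactants: 10 diol
Product: 11 C12-O-tert-butyldiphenylsilyl ether of 10
Conditions: t-BuPh2SiCl, imidazole, CH2Cl2, 0 °C
Reagents that add atoms: tert-butyldiphenylsilyl chloride, CC(C)(C)[Si](Cl)(c1ccccc1)c1ccccc1
Why: Selective silylation of the primary allylic alcohol over the hindered secondary C8 hydroxyl on steric grounds.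

Step 10
Reactants: 11 C12-O-silyl ether
Product: 12 C8-O-(4-methoxybenzyl) (PMB) ether of 11
Conditions: NaH, 4-MeOC6H4CH2Cl, Bu4NI (cat.), DMF, 0 °C to rt
Reagents that add atoms: 4-methoxybenzyl chloride, COc1ccc(CCl)cc1
Why: Williamson etherification puts on O8 a benzyl-type ether of intermediate oxidative lability, removable after DMPM and before 2-naphthylmethyl.

Step 11
Reactants: 12 fully protected cyclohexene
Product: 13 C9 allylic alcohol (DMPM removed)
Conditions: DDQ, CH2Cl2/H2O, 0 °C
Reagents that add atoms: none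
Why: Oxidative debenzylation with DDQ, in which the more electron-rich DMPM ether should be cleaved faster than the PMB ether, frees the C9 hydroxyl.

Step 12
Reactants: 13 C9 allylic alcohol
Product: 14 5,10-epoxide of 13 (epoxide oxygen cis to C9–OH, on the O8/O9 face)
Conditions: VO(acac)2 (cat.), t-BuOOH, CH2Cl2, 0 °C to rt
Reagents that add atoms: tert-butyl hydroperoxide, CC(C)(C)OO
Why: Hydroxyl-directed (vanadium-catalysed allylic alcohol) epoxidation should deliver oxygen to C5=C10 syn to C9–OH, reinforced by the C6 silyl ether on the other face, and leave the undirected 1,1-disubstituted alkene alone.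

Step 13
Reactants: 14 cis epoxy alcohol
Product: 15 C9-O-(2-naphthylmethyl) (NAP) ether of 14
Conditions: NaH, 2-(bromomethyl)naphthalene, Bu4NI (cat.), THF/DMF, 0 °C to rt
Reagents that add atoms: 2-(bromomethyl)naphthalene, BrCc1ccc2ccccc2c1
Why: Williamson etherification gives a chelating ether that is stable to the later bases and cleaved last; the cis epoxy alkoxide cannot undergo Payne rearrangement.

Step 14
Reactants: 15 epoxide
Product: 16 C5-isopropenyl C10-alcohol (isopropenyl cis to O6; C10–OH on the O8/O9 face)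
Conditions: CH2=C(CH3)MgBr, CuI (cat.), THF, −30 to 0 °C
Reagents that add atoms: isopropenylmagnesium bromide, CC(=C)[Mg]Br
Why: Copper-catalysed Grignard epoxide opening follows the Fürst–Plattner rule: trans-diaxial attack at C5 through the chair that keeps the C6, C7 and C9 substituents equatorial places isopropenyl anti to the epoxide oxygen (cis to O6) and leaves C10–OH on the O8/O9 face.

Step 15
Reactants: 16 C10 alcohol
Product: 17 C10 ketone
Conditions: Dess–Martin periodinane, NaHCO3, CH2Cl2, 0 °C
Reagents that add atoms: none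
Why: Dess–Martin oxidation under buffered, non-basic conditions should give the ketone without epimerizing or conjugating the β,γ-unsaturated C5 centre.

Step 16
Reactants: 17 C10 ketone
Product: 18 tertiary alcohol (C10 vinyl cis to C5 isopropenyl; C10–OH cis to O9)
Conditions: MgBr2·OEt2, CH2Cl2, −78 °C; then CH2=CHMgBr, −78 °C
Reagents that add atoms: vinylmagnesium bromide, C=C[Mg]Br
Why: Chelation-controlled Grignard addition (Cram chelate between the ketone and the O9 ether) with equatorial attack, the axial trajectory being blocked by the axial C8–OPMB group, should place vinyl cis to isopropenyl and the hydroxyl cis to O9.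

Step 17
Reactants: 18 tertiary alcohol
Product: 21 ten-membered enol triflate (C10–OTf; C1=C10 with C9 cis to C2; C4=C5 with C3 trans to C6), via potassium alkoxide 19 (not isolated), via potassium enolate 20 (not isolated)
Conditions: KH, 18-crown-6, THF, 0 °C to rt; then PhNTf2, −78 to 0 °C
Reagents that add atoms: N-phenylbis(trifluoromethanesulfonimide), O=S(=O)(N(c1ccccc1)S(=O)(=O)C(F)(F)F)C(F)(F)F
Why: KH converts 18 into potassium alkoxide 19, whose oxyanion weakens the C5–C10 bond so that the 1,5-diene C2=C1–C10–C5–C4=C3 undergoes a concerted [3,3]-sigmatropic shift (anionic oxy-Cope rearrangement) that forms C2–C3, breaks C5–C10 and gives the C1=C10 enolate 20 regiospecifically, which PhNTf2 traps on oxygen. The closest known reaction type is the anionic oxy-Cope ring expansion of 1,2-dialkenylcyclohexanols to cyclodec-5-enones with enolate triflation. The ten-membered ring is closed by ring expansion of the six-membered ring (suprafacial on both allyl units, six-membered chair transition state) and not by an end-to-end cyclization, so no high dilution is needed. No sp3 stereocentre is formed; the C4=C5 geometry (C3 trans to C6) follows from C6 being equatorial on the transition-state chair and the C1=C10 geometry (C9 cis to C2, oxygen trans to C2) from C9 being axial on it. The selectivity needed is reaction through the cyclohexane chair with vinyl equatorial and isopropenyl axial, which the cis vinyl/isopropenyl relationship makes possible and the equatorial C6, C7 and C9 substituents enforce, the flipped chair (leading to the other geometric isomer) having four axial groups. The stereocentres C6–C9 are spectators, and the activating oxygen ends as the triflate that is replaced in step 18.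

Step 18
Reactants: 21 enol triflate
Product: 22 C14 methyl ester (methyl cyclodeca-1(10),4-diene-10-carboxylate core)
Conditions: Pd(OAc)2 (cat.), dppp, CO (1 atm), MeOH, Et3N, DMF, 60 °C
Reagents that add atoms: carbon monoxide, [C-]#[O+]; methanol, CO
Why: Palladium-catalysed alkoxycarbonylation of the enol triflate (oxidative addition, CO insertion, methanolysis) replaces the activating oxygen on C10 by the C14 ester with retention of alkene geometry.

Step 19
Reactants: 22 C14 methyl ester
Product: 23 C6,C12-diol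
Conditions: Bu4NF, THF, 0 °C to rt
Reagents that add atoms: none
Why: Fluoride-mediated desilylation frees the C6 and C12 hydroxyls while the benzyl-type ethers on O8 and O9 stay.

Step 20
Reactants: 23 C6,C12-diol
Product: 25 trans-fused α-methylene γ-lactone (O6–C12; O8-PMB; O9-NAP), via lactol 24 (not isolated)
Conditions: TEMPO (cat.), PhI(OAc)2, CH2Cl2, rt
Reagents that add atoms: none
Why: TEMPO-catalysed oxidative lactonization: the primary allylic alcohol is oxidized selectively to the enal, which closes with the C6 hydroxyl to lactol 24 and is oxidized on to the lactone, O8 being blocked so that only the C6 lactone can form.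

Step 21
Reactants: 25 lactone
Product: 26 C8 alcohol (O9-NAP kept)
Conditions: (NH4)2Ce(NO3)6, MeCN/H2O, 0 °C
Reagents that add atoms: none
Why: Oxidative PMB ether cleavage under conditions in which the less electron-rich NAP ether should persist frees only the C8 hydroxyl.

Step 22
Reactants: 27 (E)-2-methylbut-2-en-1-ol
Product: 28 [(2R,3R)-2,3-dimethyloxiran-2-yl]methanol
Conditions: Ti(O-i-Pr)4 (cat.), D-(−)-diethyl tartrate (cat.), t-BuOOH, 4 Å molecular sieves, CH2Cl2, −20 °C
Reagents that add atoms: tert-butyl hydroperoxide, CC(C)(C)OO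
Why: Sharpless asymmetric epoxidation of the E allylic alcohol with the D-(−)-tartrate should deliver oxygen to the face that gives the (2R,3R)-epoxy alcohol.

Step 23
Reactants: 28 [(2R,3R)-2,3-dimethyloxiran-2-yl]methanol
Product: 29 (2S,3R)-2,3-dimethyloxirane-2-carboxylic acid
Conditions: TEMPO (cat.), PhI(OAc)2, MeCN/H2O, rt
Reagents that add atoms: water, O
Why: TEMPO/PhI(OAc)2 oxidation in aqueous acetonitrile takes the primary alcohol to the acid; the fully substituted α-carbon cannot epimerize and its descriptor changes only through the priority rules.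

Step 24
Reactants: 26 C8 alcohol; 29 (2S,3R)-2,3-dimethyloxirane-2-carboxylic acid
Product: 30 C8 ester (O9-NAP)
Conditions: 2,4,6-trichlorobenzoyl chloride, Et3N, THF, rt; then DMAP, toluene, 40 °C
Reagents that add atoms: none
Why: Yamaguchi esterification (mixed anhydride, DMAP acyl transfer) acylates the hindered C8 hydroxyl without touching either stereocentre of the acid.

Step 25
Reactants: 30 C8 ester
Product: 31 C9 alcohol (4,5-alkene precursor of the target)
Conditions: DDQ, CH2Cl2/H2O, rt
Reagents that add atoms: none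
Why: DDQ oxidative cleavage of the NAP ether proceeds under neutral conditions tolerated by both esters, the lactone and the acyl epoxide.

Step 26
Reactants: 31 C9 alcohol
Product: 32 target CNP0262846.1
Conditions: mCPBA, NaHCO3, CH2Cl2, 0 °C
Reagents that add atoms: 3-chloroperoxybenzoic acid, OOC(=O)c1cccc(Cl)c1
Why: Prilezhaev epoxidation is chemoselective for the only electron-rich alkene (trisubstituted C4=C5; the other two are conjugated to carbonyls) and stereospecific for the E geometry, and peripheral attack on the outer face of the alkene in the trans-lactone-locked ring should give the (4R,5R) epoxide.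

**Compound list**
1 | (1S,2S)-3-bromocyclohexa-3,5-diene-1,2-diol | O[C@H]1C=CC=C(Br)[C@H]1O | starting material
2 | 3,4-dimethoxybenzylidene acetal of 1 (both acetal epimers) | COc1ccc(C2O[C@H]3C=CC=C(Br)[C@H]3O2)cc1OC | intermediate
3 | bromodiene mono-ether (O9-DMPM, O8–H free) | O[C@H]1C=CC=C(Br)[C@H]1OCc1ccc(OC)c(OC)c1 | intermediate
4 | O8-(diethoxyphosphoryl)acetate of 3 | CCOP(=O)(OCC)CC(=O)O[C@H]1C=CC=C(Br)[C@H]1OCc1ccc(OC)c(OC)c1 | intermediate
5 | 6,7-epoxide of 4 (oxygen anti to O8/O9) | CCOP(=O)(OCC)CC(=O)O[C@H]1[C@@H]2O[C@@H]2C=C(Br)[C@H]1OCc1ccc(OC)c(OC)c1 | intermediate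
6 | debrominated vinyl epoxide | CCOP(=O)(OCC)CC(=O)O[C@H]1[C@@H]2O[C@@H]2C=C[C@H]1OCc1ccc(OC)c(OC)c1 | intermediate
7 | sodium salt of the cis-fused α-(diethoxyphosphoryl) lactone (C11 carbanion, C6–OH free) | CCOP(=O)(OCC)[C-]1C(=O)O[C@H]2[C@@H]1[C@H](O)C=C[C@H]2OCc1ccc(OC)c(OC)c1.[Na+] | intermediate
8 | cis-fused α-methylene γ-lactone (C6–OH, C5=C10, O9-DMPM) | C=C1C(=O)O[C@H]2[C@@H]1[C@H](O)C=C[C@H]2OCc1ccc(OC)c(OC)c1 | intermediate
9 | C6-O-TBS ether of 8 | C=C1C(=O)O[C@H]2[C@@H]1[C@H](O[Si](C)(C)C(C)(C)C)C=C[C@H]2OCc1ccc(OC)c(OC)c1 | intermediate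
10 | diol (C7 3-hydroxyprop-1-en-2-yl, C8–OH) | C=C(CO)[C@H]1[C@H](O[Si](C)(C)C(C)(C)C)C=C[C@@H](OCc2ccc(OC)c(OC)c2)[C@H]1O | intermediate
11 | C12-O-TBDPS ether of 10 | C=C(CO[Si](c2ccccc2)(c2ccccc2)C(C)(C)C)[C@H]1[C@H](O[Si](C)(C)C(C)(C)C)C=C[C@@H](OCc2ccc(OC)c(OC)c2)[C@H]1O | intermediate
12 | C8-O-PMB ether of 11 | C=C(CO[Si](c2ccccc2)(c2ccccc2)C(C)(C)C)[C@H]1[C@H](O[Si](C)(C)C(C)(C)C)C=C[C@@H](OCc2ccc(OC)c(OC)c2)[C@H]1OCc2ccc(OC)cc2 | intermediate
13 | C9 allylic alcohol | C=C(CO[Si](c2ccccc2)(c2ccccc2)C(C)(C)C)[C@H]1[C@H](O[Si](C)(C)C(C)(C)C)C=C[C@@H](O)[C@H]1OCc2ccc(OC)cc2 | intermediate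
14 | 5,10-epoxide of 13 (oxygen cis to C9–OH) | C=C(CO[Si](c2ccccc2)(c2ccccc2)C(C)(C)C)[C@H]1[C@H](O[Si](C)(C)C(C)(C)C)[C@H]2O[C@H]2[C@@H](O)[C@H]1OCc2ccc(OC)cc2 | intermediate
15 | C9-O-NAP ether of 14 | C=C(CO[Si](c2ccccc2)(c2ccccc2)C(C)(C)C)[C@H]1[C@H](O[Si](C)(C)C(C)(C)C)[C@H]2O[C@H]2[C@@H](OCc2ccc3ccccc3c2)[C@H]1OCc2ccc(OC)cc2 | intermediate
16 | C5-isopropenyl C10-alcohol | C=C(CO[Si](c2ccccc2)(c2ccccc2)C(C)(C)C)[C@H]1[C@H](O[Si](C)(C)C(C)(C)C)[C@H](C(C)=C)[C@@H](O)[C@@H](OCc2ccc3ccccc3c2)[C@H]1OCc2ccc(OC)cc2 | intermediate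
17 | C10 ketone | C=C(CO[Si](c2ccccc2)(c2ccccc2)C(C)(C)C)[C@H]1[C@H](O[Si](C)(C)C(C)(C)C)[C@H](C(C)=C)C(=O)[C@@H](OCc2ccc3ccccc3c2)[C@H]1OCc2ccc(OC)cc2 | intermediate
18 | tertiary alcohol (cis-1-vinyl-2-isopropenylcyclohexanol) | C=C(CO[Si](c2ccccc2)(c2ccccc2)C(C)(C)C)[C@H]1[C@H](O[Si](C)(C)C(C)(C)C)[C@H](C(C)=C)[C@](O)(C=C)[C@@H](OCc2ccc3ccccc3c2)[C@H]1OCc2ccc(OC)cc2 | intermediate
19 | potassium alkoxide of 18 | C=C(CO[Si](c2ccccc2)(c2ccccc2)C(C)(C)C)[C@H]1[C@H](O[Si](C)(C)C(C)(C)C)[C@H](C(C)=C)[C@]([O-])(C=C)[C@@H](OCc2ccc3ccccc3c2)[C@H]1OCc2ccc(OC)cc2.[K+] | intermediate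
20 | potassium enolate of the ring-expanded cyclodecadienone | C/C1=C\[C@@H](O[Si](C)(C)C(C)(C)C)[C@H](C(=C)CO[Si](c2ccccc2)(c2ccccc2)C(C)(C)C)[C@H](OCc2ccc(OC)cc2)[C@H](OCc2ccc3ccccc3c2)/C([O-])=C\CC1.[K+] | intermediate
21 | ten-membered enol triflate | C/C1=C\[C@@H](O[Si](C)(C)C(C)(C)C)[C@H](C(=C)CO[Si](c2ccccc2)(c2ccccc2)C(C)(C)C)[C@H](OCc2ccc(OC)cc2)[C@H](OCc2ccc3ccccc3c2)/C(OS(=O)(=O)C(F)(F)F)=C\CC1 | intermediate
22 | C14 methyl ester | C/C1=C\[C@@H](O[Si](C)(C)C(C)(C)C)[C@H](C(=C)CO[Si](c2ccccc2)(c2ccccc2)C(C)(C)C)[C@H](OCc2ccc(OC)cc2)[C@H](OCc2ccc3ccccc3c2)/C(C(=O)OC)=C\CC1 | intermediate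
23 | C6,C12-diol | C/C1=C\[C@@H](O)[C@H](C(=C)CO)[C@H](OCc2ccc(OC)cc2)[C@H](OCc2ccc3ccccc3c2)/C(C(=O)OC)=C\CC1 | intermediate
24 | lactol (C12 hemiacetal with O6) | C=C1C(O)O[C@H]2[C@H]1[C@H](OCc3ccc(OC)cc3)[C@H](OCc3ccc4ccccc4c3)/C(C(=O)OC)=C\CC/C(C)=C/2 | intermediate
25 | trans-fused α-methylene γ-lactone (O8-PMB, O9-NAP) | C=C1C(=O)O[C@H]2[C@H]1[C@H](OCc3ccc(OC)cc3)[C@H](OCc3ccc4ccccc4c3)/C(C(=O)OC)=C\CC/C(C)=C/2 | intermediate
26 | C8 alcohol (O9-NAP) | C=C1C(=O)O[C@H]2[C@H]1[C@H](O)[C@H](OCc3ccc4ccccc4c3)/C(C(=O)OC)=C\CC/C(C)=C/2 | intermediate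
27 | (E)-2-methylbut-2-en-1-ol | C/C=C(\C)CO | starting material
28 | [(2R,3R)-2,3-dimethyloxiran-2-yl]methanol | OC[C@@]1(C)O[C@@H]1C | intermediate
29 | (2S,3R)-2,3-dimethyloxirane-2-carboxylic acid | OC(=O)[C@@]1(C)O[C@@H]1C | intermediate
30 | C8 ester (O9-NAP) | C=C1C(=O)O[C@H]2[C@H]1[C@H](OC(=O)[C@@]3(C)O[C@@H]3C)[C@H](OCc3ccc4ccccc4c3)/C(C(=O)OC)=C\CC/C(C)=C/2 | intermediate
31 | C9 alcohol with C4=C5 alkene | C=C1C(=O)O[C@H]2[C@H]1[C@H](OC(=O)[C@@]3(C)O[C@@H]3C)[C@H](O)/C(C(=O)OC)=C\CC/C(C)=C/2 | intermediate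
32 | CNP0262846.1 | C=C1C(=O)O[C@H]2[C@H]1[C@H](OC(=O)[C@@]1(C)O[C@@H]1C)[C@H](O)/C(C(=O)OC)=C\CC[C@@]1(C)O[C@H]21 | target

Total step count: 26. Longest linear sequence: 24 steps (steps 1–21 and 24–26; steps 22–23 make the acid in parallel).

**Steps most likely to fail**

Step 6. The soft phosphonate carbanion may open the epoxide at the allylic carbon C6 in a six-membered endo closure, or react so slowly that base-induced isomerization of the vinyl epoxide competes. The fallback sets out from 3 and separates carbon–carbon bond formation from methylenation. Acetylation gives the O8 acetate F1, and epoxidation and tin hydride reduction as in steps 4 and 5 give the bromo epoxide F2 and the vinyl epoxide F3. The lithium enolate (LiN(SiMe3)2) is transmetallated with Et2AlCl, and this harder aluminium ester enolate should open the epoxide at C7 to the cis-fused lactone alcohol F4. Its dianion (LDA) is aminomethylated with Eschenmoser's salt to the Mannich base F5, and quaternization with MeI followed by elimination with NaHCO3 returns to the route at 8.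

Step 16. Facial selectivity may be poor because the axial isopropenyl group on C5 crowds the equatorial trajectory, and the basic reagent may epimerize C5. The fallback sets out from 17 and builds the carbinol by methylene transfer instead of vinyl addition. Corey–Chaykovsky reaction with dimethylsulfoxonium methylide (thermodynamic, equatorial C–C bond) should give the spiro-epoxide F6 with its oxygen on the O8/O9 face. Excess dimethylsulfonium methylide then converts the epoxide into the one-carbon-homologated allylic alcohol, which is 18.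

Step 17. The potassium alkoxide may fragment or react through the flipped chair, eroding the alkene geometry, and the enolate may be protonated instead of triflated, after which its regiochemistry and geometry are lost. The fallback sets out from 18 and uses the neutral manifold. Silylation gives the trimethylsilyl ether F7, and thermal silyloxy-Cope rearrangement (toluene, sealed tube, 180 °C) through the same chair should give the ring-expanded trimethylsilyl enol ether F8. Cleavage with MeLi to the lithium enolate and trapping with PhNTf2 returns to the route at 21.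

Further compounds
F1 | step 6 | O8 acetate of 3 | CC(=O)O[C@H]1C=CC=C(Br)[C@H]1OCc1ccc(OC)c(OC)c1
F2 | step 6 | 6,7-epoxide of F1 | CC(=O)O[C@H]1[C@@H]2O[C@@H]2C=C(Br)[C@H]1OCc1ccc(OC)c(OC)c1
F3 | step 6 | debrominated vinyl epoxide acetate | CC(=O)O[C@H]1[C@@H]2O[C@@H]2C=C[C@H]1OCc1ccc(OC)c(OC)c1
F4 | step 6 | cis-fused γ-lactone alcohol (C11H2) | C1C(=O)O[C@H]2[C@@H]1[C@H](O)C=C[C@H]2OCc1ccc(OC)c(OC)c1
F5 | step 6 | α-(dimethylaminomethyl) lactone (Mannich base) | CN(C)CC1C(=O)O[C@H]2[C@@H]1[C@H](O)C=C[C@H]2OCc1ccc(OC)c(OC)c1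
F6 | step 16 | C10 spiro-epoxide of 17 | C=C(CO[Si](c2ccccc2)(c2ccccc2)C(C)(C)C)[C@H]1[C@H](O[Si](C)(C)C(C)(C)C)[C@H](C(C)=C)[C@]2(CO2)[C@@H](OCc2ccc3ccccc3c2)[C@H]1OCc2ccc(OC)cc2
F7 | step 17 | trimethylsilyl ether of 18 | C=C(CO[Si](c2ccccc2)(c2ccccc2)C(C)(C)C)[C@H]1[C@H](O[Si](C)(C)C(C)(C)C)[C@H](C(C)=C)[C@](O[Si](C)(C)C)(C=C)[C@@H](OCc2ccc3ccccc3c2)[C@H]1OCc2ccc(OC)cc2
F8 | step 17 | ten-membered trimethylsilyl enol ether | C/C1=C\[C@@H](O[Si](C)(C)C(C)(C)C)[C@H](C(=C)CO[Si](c2ccccc2)(c2ccccc2)C(C)(C)C)[C@H](OCc2ccc(OC)cc2)[C@H](OCc2ccc3ccccc3c2)/C(O[Si](C)(C)C)=C\CC1
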